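**Plan**

1. Numbering follows 2,3-dihydro-1-benzofuran: ring B is O1, C2, C3, C3a, C7a and ring A is C3a, C4, C5, C6, C7, C7a. The retrosynthesis cuts, in this order, the two C5–prenyl bonds (back to an aromatic acylphloroglucinol), the C7–C(=O) bond, the C3–C2 bond of ring B and the aryl O–CH2 ether bond.
2. Forward: ring A is bought as a benzaldehyde whose formyl carbon becomes C3. The side chain is hung on one phenol oxygen, ring B is closed by forming C3–C2, the isobutyryl group is placed at C7, the oxygens are freed, and C5 is prenylated twice with loss of aromaticity.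
3. Enabling feature: ring B carries the only stereocentre, C2, as an O–CH carbon bonded directly to the benzylic CH2 (C3). A carbene at C3 therefore lies five atoms from the hydrogens of an ortho O–CH2 group, so one C–H insertion closes ring B and creates C2.
4. Stereochemistry: C2 (R) is set by a chiral cobalt porphyrin in that insertion; no later step makes or breaks a bond at C2.
5. The second ortho oxygen (C4–O) is carried as a silyl ether: it offers the carbene no C–H bond, turns metalation away from C5 and leaves with fluoride. The C6 methyl ether is removed by chelation to the C7 ketone.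

Key step: step 4

Assumption: which enantiomer of the porphyrin ligand gives (R) at C2 is settled in a trial run and the route is written for that enantiomer; the target is drawn as the enol tautomer of the given SMILES, the tautomers being in free exchange.

**Step 1**
Reactants: 1 2,6-dihydroxy-4-methoxybenzaldehyde; 2 2,2-dimethyloxirane
Product: 3 2-hydroxy-6-(2-hydroxy-2-methylpropoxy)-4-methoxybenzaldehyde
Conditions: K2CO3 (0.3 equiv), DMF, 80 °C, sealed tube
Reagents that add atoms: none
Why: Phenoxide opening of the epoxide at its unhindered CH2 carbon (SN2 epoxide ring opening, a Williamson-type etherification) should give the aryl ether of the tertiary alcohol, and the second phenol, hydrogen-bonded to the aldehyde, should hold the reaction at the mono-ether.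

**Step 2**
Reactants: 3 2-hydroxy-6-(2-hydroxy-2-methylpropoxy)-4-methoxybenzaldehyde
Product: 4 2-[(tert-butyldimethylsilyl)oxy]-6-{2-[(tert-butyldimethylsilyl)oxy]-2-methylpropoxy}-4-methoxybenzaldehyde
Conditions: TBSOTf (2.5 equiv), 2,6-lutidine, CH2Cl2, 0 °C → rt
Reagents that add atoms: tert-butyldimethylsilyl trifluoromethanesulfonate, CC(C)(C)[Si](C)(C)OS(=O)(=O)C(F)(F)F
Why: Silylation with a silyl triflate and a hindered pyridine base should cover the chelated phenol and the tertiary alcohol in one operation, the aldehyde being engaged only reversibly and returned on work-up.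

**Step 3**
Reactants: 4 2-[(tert-butyldimethylsilyl)oxy]-6-{2-[(tert-butyldimethylsilyl)oxy]-2-methylpropoxy}-4-methoxybenzaldehyde
Product: 5 N'-[(E)-(2-[(tert-butyldimethylsilyl)oxy]-6-{2-[(tert-butyldimethylsilyl)oxy]-2-methylpropoxy}-4-methoxyphenyl)methylidene]-4-methylbenzenesulfonohydrazide
Conditions: TsNHNH2, THF, MgSO4, 40 °C
Reagents that add atoms: p-toluenesulfonohydrazide, Cc1ccc(cc1)S(=O)(=O)NN
Why: Condensation of an aldehyde with a sulfonylhydrazide (hydrazone formation) under neutral, aprotic conditions should give the (E)-tosylhydrazone without disturbing either silyl ether.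

**Step 4**
Reactants: 5 N'-[(E)-(2-[(tert-butyldimethylsilyl)oxy]-6-{2-[(tert-butyldimethylsilyl)oxy]-2-methylpropoxy}-4-methoxyphenyl)methylidene]-4-methylbenzenesulfonohydrazide
Product: 7 (2R)-4-[(tert-butyldimethylsilyl)oxy]-2-{2-[(tert-butyldimethylsilyl)oxy]propan-2-yl}-6-methoxy-2,3-dihydro-1-benzofuran, via aryldiazomethane 6 (not isolated)
Conditions: Cs2CO3 (2 equiv), [Co(3,5-DitBu-ChenPhyrin)] (2 mol %, a D2-symmetric chiral amidoporphyrin complex of divalent cobalt), 1,4-dioxane, 40 °C
Reagents that add atoms: none
Why: Cs2CO3 converts the tosylhydrazone into aryldiazomethane 6 (Bamford–Stevens), which the divalent cobalt porphyrin takes up with loss of N2 as a trivalent cobalt carbene radical centred on C3. This radical abstracts one hydrogen of the ortho O–CH2 group through a six-membered transition state (1,5-hydrogen-atom transfer), and the alpha-oxy radical so formed displaces cobalt from C3 to make the C3–C2 bond. The closest known reaction type is the enantioselective intramolecular radical C–H alkylation of aryldiazomethanes generated in situ from aldehyde tosylhydrazones under chiral cobalt amidoporphyrins, which furnishes 2-substituted indolines and 2,3-dihydrobenzofurans. Ring B closes as a five-membered ring by this net 1,5 C–H insertion, the bond-forming event being a 5-exo-tet radical substitution at C3. C2 is under catalyst control: the chiral amide pocket of the porphyrin picks one of the two enantiotopic O–CH2 hydrogens and holds one face of the radical during ring closure. The step needs insertion at this CH2 alone and no carbene dimerisation: the other ortho oxygen bears a silyl group with no C–H bond five atoms from C3, the methoxy group is para and out of reach, C3 has no neighbouring hydrogen for a 1,2-shift, and the metal-bound radical is far less prone to azine or stilbene formation than a dirhodium carbene.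

**Step 5**
Reactants: 7 (2R)-4-[(tert-butyldimethylsilyl)oxy]-2-{2-[(tert-butyldimethylsilyl)oxy]propan-2-yl}-6-methoxy-2,3-dihydro-1-benzofuran; 8 N-methoxy-N,2-dimethylpropanamide (N-methoxy-N-methylisobutyramide)
Product: 11 1-[(2R)-4-[(tert-butyldimethylsilyl)oxy]-2-{2-[(tert-butyldimethylsilyl)oxy]propan-2-yl}-6-methoxy-2,3-dihydro-1-benzofuran-7-yl]-2-methylpropan-1-one, via aryllithium 9 (not isolated), via tetrahedral lithium adduct 10 (not isolated)
Conditions: n-BuLi, TMEDA, THF, −20 → 0 °C; then 8, −78 °C → rt; then H2O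
Reagents that add atoms: none
Why: Directed ortho-metalation should take place at C7–H, which lies between the methoxy oxygen and O1 (both able to hold lithium) while C5–H is walled in by the bulky, poorly coordinating silyloxy group, and the aryllithium then acylates the Weinreb amide through a chelated adduct that cannot over-add and gives the ketone on aqueous work-up (Weinreb ketone synthesis).

**Step 6**
Reactants: 11 1-[(2R)-4-[(tert-butyldimethylsilyl)oxy]-2-{2-[(tert-butyldimethylsilyl)oxy]propan-2-yl}-6-methoxy-2,3-dihydro-1-benzofuran-7-yl]-2-methylpropan-1-one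
Product: 13 1-[(2R)-4-[(tert-butyldimethylsilyl)oxy]-2-{2-[(tert-butyldimethylsilyl)oxy]propan-2-yl}-6-hydroxy-2,3-dihydro-1-benzofuran-7-yl]-2-methylpropan-1-one, via dichloroboron chelate 12 (not isolated)
Conditions: BCl3 (1.2 equiv), CH2Cl2, −78 → −20 °C; then H2O
Reagents that add atoms: none
Why: Chelation-controlled demethylation of an ortho-acyl aryl methyl ether: boron bridges the ketone and methoxy oxygens and chloride removes the methyl group by SN2 at low temperature, where the hindered silyl ethers and the secondary O1–C2 bond (no easy SN2 or ionisation) should stay intact.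

**Step 7**
Reactants: 13 1-[(2R)-4-[(tert-butyldimethylsilyl)oxy]-2-{2-[(tert-butyldimethylsilyl)oxy]propan-2-yl}-6-hydroxy-2,3-dihydro-1-benzofuran-7-yl]-2-methylpropan-1-one
Product: 14 1-[(2R)-4,6-dihydroxy-2-(2-hydroxypropan-2-yl)-2,3-dihydro-1-benzofuran-7-yl]-2-methylpropan-1-one
Conditions: TBAF (5 equiv), THF, 0 → 50 °C; then H2O
Reagents that add atoms: none
Why: Fluoride-mediated desilylation should free the phenol at once and the hindered tertiary alcohol on warming, without touching the ketone or C2.

**Step 8**
Reactants: 14 1-[(2R)-4,6-dihydroxy-2-(2-hydroxypropan-2-yl)-2,3-dihydro-1-benzofuran-7-yl]-2-methylpropan-1-one; 15 1-bromo-3-methylbut-2-ene (prenyl bromide)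
Product: 17 garcinielliptone HC, (2R,7Z)-7-(1-hydroxy-2-methylpropylidene)-2-(2-hydroxypropan-2-yl)-5,5-bis(3-methylbut-2-en-1-yl)-2,3-dihydro-1-benzofuran-4,6(5H,7H)-dione, via 5-prenyl phenol 16 (not isolated)
Conditions: 15 (2.4 equiv), 10% aq. KOH, 0 °C → rt
Reagents that add atoms: none
Why: Base-mediated dearomative double C-alkylation of an acylphloroglucinol (the classical route to gem-diprenylated hop acids): the dianion is alkylated by SN2 at C5, the only free ring carbon and flanked by both phenoxides, and a second alkylation at the same carbon breaks aromaticity to give the enolised triketone, with the protic medium favouring carbon over oxygen and C2 left untouched.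

**Compound list**

1 | 2,6-dihydroxy-4-methoxybenzaldehyde | COc1cc(O)c(C=O)c(O)c1 | starting material
2 | 2,2-dimethyloxirane | CC1(C)CO1 | starting material
3 | 2-hydroxy-6-(2-hydroxy-2-methylpropoxy)-4-methoxybenzaldehyde | COc1cc(O)c(C=O)c(OCC(C)(C)O)c1 | intermediate
4 | 2-[(tert-butyldimethylsilyl)oxy]-6-{2-[(tert-butyldimethylsilyl)oxy]-2-methylpropoxy}-4-methoxybenzaldehyde | COc1cc(O[Si](C)(C)C(C)(C)C)c(C=O)c(OCC(C)(C)O[Si](C)(C)C(C)(C)C)c1 | intermediate
5 | (E)-tosylhydrazone of 4 | COc1cc(O[Si](C)(C)C(C)(C)C)c(/C=N/NS(=O)(=O)c2ccc(C)cc2)c(OCC(C)(C)O[Si](C)(C)C(C)(C)C)c1 | intermediate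
6 | 1-[(tert-butyldimethylsilyl)oxy]-3-{2-[(tert-butyldimethylsilyl)oxy]-2-methylpropoxy}-2-(diazomethyl)-5-methoxybenzene | COc1cc(O[Si](C)(C)C(C)(C)C)c(C=[N+]=[N-])c(OCC(C)(C)O[Si](C)(C)C(C)(C)C)c1 | intermediate (not isolated)
7 | (2R)-4-[(tert-butyldimethylsilyl)oxy]-2-{2-[(tert-butyldimethylsilyl)oxy]propan-2-yl}-6-methoxy-2,3-dihydro-1-benzofuran | COc1cc(O[Si](C)(C)C(C)(C)C)c2C[C@H](C(C)(C)O[Si](C)(C)C(C)(C)C)Oc2c1 | intermediate
8 | N-methoxy-N,2-dimethylpropanamide | CC(C)C(=O)N(C)OC | starting material
9 | 7-lithio derivative of 7 | COc1cc(O[Si](C)(C)C(C)(C)C)c2C[C@H](C(C)(C)O[Si](C)(C)C(C)(C)C)Oc2c1[Li] | intermediate (not isolated)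
10 | lithium alkoxide of the N-methoxy-N-methyl hemiaminal formed from 9 and 8 (carbinol carbon unassigned) | COc1cc(O[Si](C)(C)C(C)(C)C)c2C[C@H](C(C)(C)O[Si](C)(C)C(C)(C)C)Oc2c1C(O[Li])(N(C)OC)C(C)C | intermediate (not isolated)
11 | 1-[(2R)-4-[(tert-butyldimethylsilyl)oxy]-2-{2-[(tert-butyldimethylsilyl)oxy]propan-2-yl}-6-methoxy-2,3-dihydro-1-benzofuran-7-yl]-2-methylpropan-1-one | COc1cc(O[Si](C)(C)C(C)(C)C)c2C[C@H](C(C)(C)O[Si](C)(C)C(C)(C)C)Oc2c1C(=O)C(C)C | intermediate
12 | 6-O-dichloroboryl derivative of 13 (boron also bound to the ketone oxygen) | ClB(Cl)Oc1cc(O[Si](C)(C)C(C)(C)C)c2C[C@H](C(C)(C)O[Si](C)(C)C(C)(C)C)Oc2c1C(=O)C(C)C | intermediate (not isolated)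
13 | 1-[(2R)-4-[(tert-butyldimethylsilyl)oxy]-2-{2-[(tert-butyldimethylsilyl)oxy]propan-2-yl}-6-hydroxy-2,3-dihydro-1-benzofuran-7-yl]-2-methylpropan-1-one | Oc1cc(O[Si](C)(C)C(C)(C)C)c2C[C@H](C(C)(C)O[Si](C)(C)C(C)(C)C)Oc2c1C(=O)C(C)C | intermediate
14 | 1-[(2R)-4,6-dihydroxy-2-(2-hydroxypropan-2-yl)-2,3-dihydro-1-benzofuran-7-yl]-2-methylpropan-1-one | Oc1cc(O)c2C[C@H](C(C)(C)O)Oc2c1C(=O)C(C)C | intermediate
15 | 1-bromo-3-methylbut-2-ene | CC(C)=CCBr | starting material
16 | 1-[(2R)-4,6-dihydroxy-2-(2-hydroxypropan-2-yl)-5-(3-methylbut-2-en-1-yl)-2,3-dihydro-1-benzofuran-7-yl]-2-methylpropan-1-one | Oc1c(CC=C(C)C)c(O)c2C[C@H](C(C)(C)O)Oc2c1C(=O)C(C)C | intermediate (not isolated)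
17 | garcinielliptone HC, (2R,7Z)-7-(1-hydroxy-2-methylpropylidene)-2-(2-hydroxypropan-2-yl)-5,5-bis(3-methylbut-2-en-1-yl)-2,3-dihydro-1-benzofuran-4,6(5H,7H)-dione | CC(C)=CCC1(CC=C(C)C)C(=O)C2=C(O[C@@H](C(C)(C)O)C2)/C(=C(/O)C(C)C)C1=O | target

**Step count and risks**

Total steps: 8. Longest linear sequence: 8 steps (1 to 17).

Steps most likely to fail:

Step 4. Hydrogen transfer from the crowded O–CH2 group, which is inductively deactivated by the neighbouring silyloxy carbon, may be slower than loss of the diazo compound to azine and stilbene. The aryl silyl ether may be stripped by carbonate, and the crowded substrate may fit the chiral pocket poorly, giving weak discrimination between the two enantiotopic hydrogens. The fallback sets out from 1 and returns at 7. It replaces the silyloxy-isopropyl arm by an ester, so that the C–H bond to be broken is weaker and unhindered, and builds the carbinol afterwards. Aldehyde 1 would be mono-alkylated with methyl bromoacetate (K2CO3, acetone, rt) to methyl 2-(2-formyl-3-hydroxy-5-methoxyphenoxy)acetate F1. Silylation (TBSCl, imidazole, DMF) would give methyl 2-{3-[(tert-butyldimethylsilyl)oxy]-2-formyl-5-methoxyphenoxy}acetate F2. Condensation with TsNHNH2 would give methyl 2-{3-[(tert-butyldimethylsilyl)oxy]-5-methoxy-2-[(E)-(2-tosylhydrazinylidene)methyl]phenoxy}acetate F3. Under the conditions of step 4 the derived methyl 2-{3-[(tert-butyldimethylsilyl)oxy]-2-(diazomethyl)-5-methoxyphenoxy}acetate F4 should cyclise through a captodatively stabilised O–CH(CO2Me) radical to methyl (2R)-4-[(tert-butyldimethylsilyl)oxy]-6-methoxy-2,3-dihydro-1-benzofuran-2-carboxylate F5. Excess MeMgBr (THF, −78 → 0 °C) should then convert the ester into 2-[(2R)-4-[(tert-butyldimethylsilyl)oxy]-6-methoxy-2,3-dihydro-1-benzofuran-2-yl]propan-2-ol F6, and TBSOTf with 2,6-lutidine would give 7.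

Step 5. Deprotonation may stray to C5 and be followed by migration of silicon from oxygen to carbon, butyllithium may attack the aryl silyl ether at silicon, or the hindered aryllithium may enolise the amide and return 7. The fallback sets out from 7 and returns at 11 without a new compound (F0). It is an electrophilic route: Friedel–Crafts acylation with isobutyryl chloride and SnCl4 in CH2Cl2 at −78 °C. The ring is a phloroglucinol triether and C5 is screened by the silyloxy and methoxy groups, so the acylium ion should enter at C7.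

Step 8. Alkylation may go to the unchelated C4 oxygen instead of carbon, stall after the first prenyl group, or continue on the enol oxygen of the product. The fallback sets out from 14 and returns at 17 through 16, without a new compound (F0). It is a Tsuji–Trost prenylation with tert-butyl (3-methylbut-2-en-1-yl) carbonate and Pd(PPh3)4 (a zerovalent palladium complex) in THF at rt. O-Allylation is reversible under palladium, and the soft carbon nucleophile attacks the unsubstituted terminus of the prenyl ligand, so the doubly C5-alkylated product should accumulate.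

**Further compounds**

F1 | step 4 | methyl 2-(2-formyl-3-hydroxy-5-methoxyphenoxy)acetate | COC(=O)COc1cc(OC)cc(O)c1C=O
F2 | step 4 | methyl 2-{3-[(tert-butyldimethylsilyl)oxy]-2-formyl-5-methoxyphenoxy}acetate | COC(=O)COc1cc(OC)cc(O[Si](C)(C)C(C)(C)C)c1C=O
F3 | step 4 | methyl 2-{3-[(tert-butyldimethylsilyl)oxy]-5-methoxy-2-[(E)-(2-tosylhydrazinylidene)methyl]phenoxy}acetate | COC(=O)COc1cc(OC)cc(O[Si](C)(C)C(C)(C)C)c1/C=N/NS(=O)(=O)c1ccc(C)cc1
F4 | step 4 | methyl 2-{3-[(tert-butyldimethylsilyl)oxy]-2-(diazomethyl)-5-methoxyphenoxy}acetate | COC(=O)COc1cc(OC)cc(O[Si](C)(C)C(C)(C)C)c1C=[N+]=[N-]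
F5 | step 4 | methyl (2R)-4-[(tert-butyldimethylsilyl)oxy]-6-methoxy-2,3-dihydro-1-benzofuran-2-carboxylate | COc1cc(O[Si](C)(C)C(C)(C)C)c2C[C@H](C(=O)OC)Oc2c1
F6 | step 4 | 2-[(2R)-4-[(tert-butyldimethylsilyl)oxy]-6-methoxy-2,3-dihydro-1-benzofuran-2-yl]propan-2-ol | COc1cc(O[Si](C)(C)C(C)(C)C)c2C[C@H](C(C)(C)O)Oc2c1
F0 | step 5 | none | none
F0 | step 8 | none | none
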